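The target is an achiral ester whose acyl part, C2–C28, is one straight saturated chain with no heteroatom, branch or stereocentre, so every CH2–CH2 bond in it is a possible seam. The route opens C11–C12 (counting from the ester carbonyl, C1) and closes it by a crossed Kolbe electrolysis: stearic acid brings C12–C28 as a heptadecyl radical, and the monobenzyl ester of dodecanedioic acid brings C1–C11 with the benzyl ester and its phenyl ring already attached. A single anodic operation therefore makes the only strategic C–C bond and gives the target directly. The half-ester precursor comes in two steps from the diacid and benzyl alcohol.

Key step: step 5

Remark on the chemistry: the target has no stereocentre, so its SMILES is taken as written. Steps 3, 4 and 5 are one and the same electrolysis of a single charge in a single cell. That cell delivers three coupling products, and each is written as a step of its own, so that the two homo-coupling coproducts, which are separated and not carried on, stand in the route with a number and a defined origin.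

Step 1
Reactants: 1 dodecanedioic acid; 2 benzyl alcohol
Product: 3 dibenzyl dodecanedioate
Conditions: 2 (3 equiv), TsOH·H2O (5 mol %), toluene, reflux, Dean–Stark; aq NaHCO3 wash, excess 2 distilled off in vacuo, short SiO2 plug
Reagents that add atoms: none
Why: Fischer esterification of both carboxyl groups, driven to the diester by azeotropic removal of water and the excess of alcohol, on a chain that carries nothing else an acid could attack.

Step 2
Reactants: 3 dibenzyl dodecanedioate
Product: 4 benzyl hydrogen dodecanedioate (12-(benzyloxy)-12-oxododecanoic acid)
Conditions: KOH (1.0 equiv) in BnOH, added dropwise to 3 in THF, 0 °C to rt; 1 M HCl to pH 2, EtOAc; BnOH distilled off in vacuo; cold toluene trituration to remove 1; SiO2 (hexane/EtOAc, 1 % AcOH); recovered 3 resubmitted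
Reagents that add atoms: potassium hydroxide, [K+].[OH-]
Why: Saponification (acyl substitution by hydroxide) held at one ester group by the single equivalent of base, with benzyl alcohol as cosolvent so that any alkoxide exchange is degenerate; the two ends of the C12 chain react independently, so a statistical mixture is the worst case, from which neutral 3 runs ahead of 4 on silica and the sparingly soluble diacid 1 is filtered off, both for re-use.

Step 3
Reactants: 5 stearic acid (octadecanoic acid), two molecules
Product: 6 tetratriacontane
Conditions: the electrolysis of step 5: 4 (1 equiv), 5 (3 equiv), Et3N (5 mol % of total acid), MeOH/hexane, smooth Pt anode, Pt cathode, undivided cell, ca. 0.3 A cm−2, 40–45 °C; first SiO2 fraction (hexane)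
Reagents that add atoms: none
Why: Kolbe electrolysis in its homo-coupling mode: because 5 is present in threefold excess, most heptadecyl radicals formed by anodic decarboxylation meet one of their own kind on the platinum surface and dimerise to the C34 alkane, which carries no polar group and should therefore run ahead of everything else on silica.

Step 4
Reactants: 4 benzyl hydrogen dodecanedioate, two molecules
Product: 7 dibenzyl docosanedioate
Conditions: the electrolysis of step 5 (same cell, same charge); last ester fraction from SiO2 (hexane/EtOAc)
Reagents that add atoms: none
Why: Kolbe homo-coupling of two 10-(benzyloxycarbonyl)decyl radicals from 4, expected only as a minor pathway because 4 is the minority acid in the cell; with two ester groups the C22 diester should be held longer on silica than the monoester 8 and is removed there.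

Step 5
Reactants: 4 benzyl hydrogen dodecanedioate; 5 stearic acid (octadecanoic acid)
Product: 8 benzyl octacosanoate
Conditions: 4 (1 equiv), 5 (3 equiv), Et3N (5 mol % of total acid), MeOH/hexane, smooth Pt anode, Pt cathode, undivided cell, ca. 0.3 A cm−2, 40–45 °C, ca. 1 F per mol of acid, stopped while still acidic; SiO2 (hexane, then hexane/EtOAc), recrystallisation from acetone
Reagents that add atoms: none
Why: One-electron discharge of the two carboxylates on smooth platinum gives acyloxy radicals that extrude CO2 at once, and because the current density is high the heptadecyl radical from 5 and the 10-(benzyloxycarbonyl)decyl radical from 4 are generated side by side on the surface and combine to the C11–C12 sp3–sp3 bond, while the acid protons are reduced to H2 at the cathode. The reaction type is the crossed Kolbe electrolysis of a fatty acid with an alkyl hydrogen alkanedioate, the established anodic chain extension of saturated esters, used here with a benzyl instead of a methyl half-ester. No ring is closed and no stereocentre is created, so chemoselectivity is the only demand. Cross- against homo-coupling is statistical and is biased by the threefold excess of cheap 5, which should send most of the ester radicals into 8; the homodimers 6 (eluted first, with hexane) and 7 (more polar, eluted after 8) are removed on silica. Neither acid carries a substituent on its alpha carbon that would stabilise a cation, so the primary radicals should couple instead of being oxidised a second time, and a (CH2)10 spacer separates the benzyl ester of 4 from the carboxylate being discharged. Because the only cation in the electrolyte is Et3NH+ and free acid is present to the end, no alkoxide can accumulate at the cathode, which should protect the benzyl ester from methanolysis, and the hexane cosolvent keeps the waxy products in solution and off the electrodes.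

Compound list
1 | dodecanedioic acid | OC(=O)CCCCCCCCCCC(=O)O | starting material
2 | benzyl alcohol | OCc1ccccc1 | starting material
3 | dibenzyl dodecanedioate | O=C(CCCCCCCCCCC(=O)OCc1ccccc1)OCc1ccccc1 | intermediate
4 | benzyl hydrogen dodecanedioate (12-(benzyloxy)-12-oxododecanoic acid) | OC(=O)CCCCCCCCCCC(=O)OCc1ccccc1 | intermediate
5 | stearic acid (octadecanoic acid) | CCCCCCCCCCCCCCCCCC(=O)O | starting material
6 | tetratriacontane | CCCCCCCCCCCCCCCCCCCCCCCCCCCCCCCCCC | intermediate (coproduct of the electrolysis, separated and not carried on)
7 | dibenzyl docosanedioate | O=C(CCCCCCCCCCCCCCCCCCCCC(=O)OCc1ccccc1)OCc1ccccc1 | intermediate (coproduct of the electrolysis, separated and not carried on)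
8 | benzyl octacosanoate | CCCCCCCCCCCCCCCCCCCCCCCCCCCC(=O)OCc1ccccc1 | target

Total step count: 5 (steps 3, 4 and 5 are a single electrolysis, so three laboratory operations)
Longest linear sequence: 3 steps (steps 1, 2 and 5: 1 → 3 → 4 → 8)

Steps most likely to fail

Step 5 (crossed Kolbe electrolysis). Three processes could spoil it:
- Passivation: a waxy film may grow on the anode, the current density at the free metal drifts, and two-electron oxidation and disproportionation of the radicals take over from coupling.
- Homo-coupling: the pathways of steps 3 and 4 may consume more of the half-ester than the excess of 5 allows for.
- Ester exchange: benzyl may be exchanged for methyl in the cathode layer.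

The fallback forms the same C11–C12 bond by a polar route. It sets out from benzyl alcohol 2, which is esterified with purchased 11-bromoundecanoic acid (TsOH, toluene, Dean–Stark) to benzyl 11-bromoundecanoate F1. Purchased 1-bromoheptadecane is converted with magnesium turnings in THF into heptadecylmagnesium bromide F2. F2 is added slowly to F1 in THF/NMP at 0 °C in the presence of Li2CuCl4 (3 mol %), so that copper-catalysed alkyl–alkyl coupling at the primary bromide outruns addition to the ester. The fallback comes back to the route at 8.

Step 2 (monosaponification). Hydrolysis may run on to the diacid, the potassium soap of the half-ester may give emulsions on work-up, and the three-component mixture may separate poorly. The fallback avoids any statistical mixture. It sets out from benzyl alcohol 2, used in large excess to esterify purchased 12-hydroxydodecanoic acid (TsOH, toluene, Dean–Stark; excess 2 distilled off), so that oligoesters of the hydroxy acid are alcoholysed as well, giving benzyl 12-hydroxydodecanoate F3. The primary alcohol of F3 is then oxidised to the carboxylic acid with catalytic TEMPO and PhI(OAc)2 in MeCN/water, which leaves the benzyl ester untouched. The fallback comes back to the route at 4.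

Step 1 (double esterification). The second carboxyl group may esterify incompletely, benzyl alcohol may self-condense to its ether under acid, and the high-boiling excess alcohol may be hard to remove completely. The fallback sets out from 1 and replaces the equilibrium acylation by O-alkylation of the dicarboxylate with benzyl bromide (2.2 equiv, K2CO3, DMF, 60 °C). This forms the O–CH2 bonds irreversibly and comes back to the route at 3; no new compound is made on the way (F0).

Further compounds
F1 | step 5 | benzyl 11-bromoundecanoate | BrCCCCCCCCCCC(=O)OCc1ccccc1
F2 | step 5 | heptadecylmagnesium bromide | CCCCCCCCCCCCCCCCC[Mg]Br
F3 | step 2 | benzyl 12-hydroxydodecanoate | OCCCCCCCCCCCC(=O)OCc1ccccc1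
F0 | step 1 | none | none
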